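The rate constants were drawn at random within sensible limits.

**Turnover unit.** One turnover is a rate constant times a concentration times a time, a plain count with no unit left. You can count it by hand before anything is run. Here X and dissolved G compete for E, and G comes from solid Q.

    E + X → E.X (k1 = 0.55 L mol⁻¹ s⁻¹, Ea1 = 47.0 kJ mol⁻¹)
    E + G → E.G (k2 = 1.2 L mol⁻¹ s⁻¹, Ea2 = 65.0 kJ mol⁻¹)
    E + E.X ⇌ E.E.X, settled at all times (K3 = 220 L mol⁻¹, ΔH3 = −32.0 kJ mol⁻¹)
    2 E → E2 (k4 = 8.5 × 10⁻⁴ L mol⁻¹ s⁻¹, Ea4 = 70.0 kJ mol⁻¹)
    Q ⇌ G, rate k5*(cs5 - [G]) while solid is left; crystals form when [G] > cs5 (cs5 = 7.4 mM, k5 = 0.015 s⁻¹)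
    (constants at 40 °C)

| setting | Sunday's | Tuesday's | Thursday's |
|---|---|---|---|
| E | 0.011 M | 0.011 M | 0.011 M |
| X | 1.00 equiv | 1.00 equiv | 1.00 equiv |
| Q | 3.00 equiv | 3.00 equiv | 3.00 equiv |
| temperature | 10 °C | 40 °C | −20 °C |
| time | 40 min | 40 min | 40 min |

- percentages count the E that a species holds: one E.E.X or E2 counts as two
- E.X is meant together with its E.E.X
- a step written with two of one species runs at k times the square of its concentration and takes two of it each time
- solid, in amounts per volume of the solution: Q
- the constants hold at 40 °C; other temperatures follow from the activation energies and enthalpies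
- at the start none of Q is in solution
- in an amount of E.X, one E.E.X counts as one E.X

- the flask with the highest amount of E.X, in percent of the E charged ("all alike" if they lie within 1.5 percentage points) (Sunday's / Tuesday's / Thursday's / all alike)
- final E.X, as a percentage of the E charged, in Sunday's
- final E.X, as a percentage of the E charged, in Tuesday's
- final E.X, as a percentage of the E charged, in Thursday's

**Two counts.** In Tuesday's flask, at 40 °C, X at its charge gives 14.5 turnovers in 40 min, so E has time to finish. G at its solubility gives 21.3. I carry their quotient, 1.47. Call it the split number: turnovers of E on G for each one on X, with G at solubility and X at full charge.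

**First share.** With X held at its charge, E.X would get 40.5 % of the E. But X falls as it is used, so I take it at the midpoint of its fall. That gives 35.2 % for Tuesday's, and I commit to it.

**Weak link.** That number has G at solubility from the first moment, yet G starts from nothing and rises with a time of 66.7 s. So X runs ahead for 0.403 turnovers. With equal charges, that makes 28.7 % of the E into E.X. The remaining E divides as before, with X lowered. Tuesday's then ends near 49.3 %.

**Colder flasks.** Sunday's 10 °C lies close to 8.2 °C, where steps 1 and 2 have like constants, so its split is near 0.673. Its E.X would end near 51.0 % once E is gone. But its count is only about 1.89, and I have not reckoned the E held in E.E.X. So my ranking of Sunday's against Tuesday's stays open. Thursday's count is 0.201, which gives 16.7 % with G ignored.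

**The forecast.** It names Tuesday's, with 43 % for Sunday's, 47.5 % for Tuesday's and 15 % for Thursday's. It holds that “E.X gets its share mainly because G needs a minute or so to dissolve”. My Tuesday figure stands above its value, and where I leave the ranking open, it commits.

**The result.** The simulation gives Tuesday's, with 42.6 % for Sunday's, 47.9 % for Tuesday's and 15.1 % for Thursday's, so the forecast holds. In Sunday's flask, the rate of E on X over that on G falls from 390 just after the start to 0.82 at 40.0 min, where X stands at 57.4 % of its charge and the split number gives 0.853. In the neighbour of Sunday's flask with 0.0027 M of E, the split number grows to 2.74, and that flask holds 58.9 % of E.G against 20.3 % of E.X, a ratio of 2.90.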